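The data are simulated for an exercise; scatter was added.

The time asked about was 2.0 h, and Thursday's run had followed this stirred flask of solid substrate and reagent to 25.0 min, so I reckoned from the rate at which the solid went.

- Thursday's: solid substrate 0.20 M; reagent 2.5 equiv; the very flask that is asked about, followed so far
- flask: solid substrate 0.20 M; reagent 2.50 equiv; time 2.0 h

Thursday's run (percent of the solid substrate charged)

| time / min | solid substrate / % | single product / % | other mono adduct / % |
|---|---|---|---|
| 2.00 | 99.8 | 0.3 | 0 |
| 4.00 | 99.1 | 0.3 | 0.5 |
| 10.0 | 97.6 | 0.4 | 0.5 |
| 25.0 | 95.7 | 0.9 | 0 |

(each reading ± 0.5 percentage points)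

- solid substrate is a solid; its amount is given per volume of the solution
- on the list of suspects stand: reagent + single product -> bis adduct + by-product; starting material <-> dormant form; starting material + reagent -> single product + by-product; starting material + reagent -> other mono adduct + by-product; solid substrate <-> starting material; reagent + other mono adduct -> bis adduct + by-product; single product <-> isomer of the product
- at the start none of the solid substrate is in solution

1. solid substrate at 2.0 h, in percent of the solid substrate charged (only what is still solid)
2. single product at 2.0 h, in percent of the solid substrate charged
3. other mono adduct at 2.0 h, in percent of the solid substrate charged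
4. bis adduct at 2.0 h, in percent of the solid substrate charged

In Thursday's run the solid fell at 0.144 h⁻¹ of the charge over the first 10.0 min, then between 10.0 min and 25.0 min at 0.0760 h⁻¹, about half of that. I call this second figure the running rate: the fraction of the charge leaving the solid per hour once dissolved material sits at a quasi-steady state. I put the slowing down to the solution filling, since Thursday's solid had lost 4.3 percentage points against 0.9 % of single product read. Even if each lost point of solid had taken up two of reagent, Thursday's run would have used hardly any of the reagent charge, so in that run I took its factor as near one.

Replacing the curve by this mean, the early rush is worth 1.1 points at the end. The remaining 95.0 min take 12 points, which leaves 83.7 % solid. The rate's own scatter, 0.0283 h⁻¹, matters more, at 4.5 points.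

The forecast gave 90.5 % solid substrate, 4.5 % single product, 0.7 % other mono adduct and 0.2 % bis adduct, reasoning that “dissolved material stays near 4% and the reaction drains about 0.05 %/min”. Its solid stood above mine.

The flask gave 78.0 % solid substrate, 2.14 % single product, 0.0827 % other mono adduct and 6.51 % bis adduct, so the solid stood 12 points below the forecast and 5.7 points below my reckoning.

reagent + single product → bis adduct + by-product (k = 0.00120 M⁻¹ s⁻¹); starting material ⇌ dormant form (K = 1.10, k = 3.10 × 10⁻⁴ s⁻¹); starting material + reagent → single product + by-product (k = 0.00290 M⁻¹ s⁻¹); starting material + reagent → other mono adduct + by-product (k = 2.20 × 10⁻⁴ M⁻¹ s⁻¹); solid substrate ⇌ starting material, rate k5*(cs5 - [starting material]) while solid is left; crystals form when [starting material] > cs5 (solubility = 10.0 mM, k = 9.30 × 10⁻⁴ s⁻¹); reagent + other mono adduct → bis adduct + by-product (k = 0.00510 M⁻¹ s⁻¹); single product ⇌ isomer of the product (K = 5.50, k = 0.00300 s⁻¹) At 2.00 h starting material was being made 1.01 times as fast as it was used up, each step taken net. On the same flask left until 3.0 h, the running rate takes 7.6 points in the extra time and gives 70.4 % solid; that flask held 67.9 %.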